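**Retrosynthetic overview**

1. Target 18 ⇐ 17 by propionylation of the C7 tertiary alcohol.
2. 17 ⇐ 16 by α-ketol ring expansion. The feature used is C7 of the isochromene carbocycle (C4a–C5–C6–C7–C8–C8a), a carbon carrying O and CH3 between the C6 and C8 ketones. It maps onto the acetyl carbon of a 6-acetyl-6-hydroxycyclopenta[c]pyran-7-one, and the C7–C8 bond forms by shift of the ring acyl carbon.
3. 16 ⇐ 13 by C6 acetylation, reagent-controlled C6 hydroxylation (the only stereocentre made in the route) and C5 chlorination.
4. 13 ⇐ bromo formyl cyclopentenone 11 (from cyclopentane-1,3-dione) + dienyne 7 by Sonogashira coupling and 6-endo cycloisomerisation; 7 ⇐ (S)-2-methylbutan-1-ol by Wittig and Horner–Wadsworth–Emmons chain extension.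
5. Ring order: cyclopentane (purchased) → pyran (step 8) → six-membered carbocycle by expansion of the cyclopentane (step 12).

Key step: step 12

Remark (assumption): the (+)-(camphorylsulfonyl)oxaziridine is taken to deliver oxygen to the face of the enolate of 14 that gives (6R)-15. The sense of induction has to be established on the first run; if it is the opposite, the (−)-reagent is used in the same step.

Remark: 13 is drawn as the ketone and 14 as its chelated enol; both may be tautomer mixtures. Compounds 13–16 use cyclopenta[c]pyran numbering (C1, O2, C3, C4, C4a, C5, C6, C7, C7a); 17 and 18 use isochromene numbering.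

**Route**

Step 1
Reactants: 1 (S)-2-methylbutan-1-ol
Product: 3 ethyl (2E,4S)-2,4-dimethylhex-2-enoate, via (S)-2-methylbutanal 2 (not isolated)
Conditions: TEMPO (10 mol %), PhI(OAc)2, CH2Cl2, rt; then Ph3P=C(Me)CO2Et, rt
Reagents that add atoms: ethyl 2-(triphenyl-λ5-phosphanylidene)propanoate, CCOC(=O)C(C)=P(c1ccccc1)(c1ccccc1)c1ccccc1
Why: TEMPO/PhI(OAc)2 oxidation followed in the same flask by a Wittig reaction with the stabilised ylide should give the E-trisubstituted enoate, and the epimerisable α-branched aldehyde is consumed without isolation so that the S centre is kept.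

Step 2
Reactants: 3 ethyl (2E,4S)-2,4-dimethylhex-2-enoate
Product: 4 (2E,4S)-2,4-dimethylhex-2-en-1-ol
Conditions: DIBAL-H (2.2 equiv), CH2Cl2, −78 °C; aq. Rochelle salt
Reagents that add atoms: none
Why: 1,2-Reduction of the enoate by DIBAL-H should stop cleanly at the allylic alcohol without touching the alkene or the stereocentre.

Step 3
Reactants: 4 (2E,4S)-2,4-dimethylhex-2-en-1-ol
Product: 5 (2E,4S)-2,4-dimethylhex-2-enal
Conditions: MnO2 (excess), CH2Cl2, rt
Reagents that add atoms: none
Why: Allylic oxidation with MnO2 is neutral and heterogeneous, so neither the alkene geometry nor the γ-stereocentre should be affected.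

Step 4
Reactants: 5 (2E,4S)-2,4-dimethylhex-2-enal
Product: 6 trimethyl[(3E,5E,7S)-5,7-dimethylnona-3,5-dien-1-yn-1-yl]silane
Conditions: (EtO)2P(O)CH2C≡CTMS, LiHMDS, THF, −78 °C → 0 °C
Reagents that add atoms: diethyl [3-(trimethylsilyl)prop-2-yn-1-yl]phosphonate, CCOP(=O)(CC#C[Si](C)(C)C)OCC
Why: Horner–Wadsworth–Emmons olefination with the lithiated propargyl phosphonate should give mainly the 3E enyne, and 1,2-addition to the aldehyde at low temperature should outrun γ-deprotonation, which leaves the stereocentre intact.

Step 5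
Reactants: 6 trimethyl[(3E,5E,7S)-5,7-dimethylnona-3,5-dien-1-yn-1-yl]silane
Product: 7 (3E,5E,7S)-5,7-dimethylnona-3,5-dien-1-yne
Conditions: K2CO3 (0.2 equiv), MeOH, rt
Reagents that add atoms: none
Why: Methanolysis of the alkynyl C–Si bond is a standard desilylation and should leave the conjugated diene untouched.

Step 6
Reactants: 8 cyclopentane-1,3-dione
Product: 9 2-[(dimethylamino)methylidene]cyclopentane-1,3-dione
Conditions: Me2NCH(OMe)2, CH2Cl2, rt
Reagents that add atoms: N,N-dimethylformamide dimethyl acetal, COC(OC)N(C)C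
Why: Condensation of the acidic C2 position of the 1,3-dione with the amide acetal should install the future C1 carbon as a stable vinylogous amide.

Step 7
Reactants: 9 2-[(dimethylamino)methylidene]cyclopentane-1,3-dione
Product: 11 2-bromo-5-oxocyclopent-1-ene-1-carbaldehyde, via bromo iminium bromide 10 (not isolated)
Conditions: (COBr)2, CH2Cl2, −20 → 0 °C; then ice-water, 0 °C
Reagents that add atoms: oxalyl bromide, O=C(Br)C(=O)Br; water, O
Why: Vilsmeier-type activation of the vinylogous amide (O-acylation, then bromide addition–elimination) should give the β-bromo vinyl iminium salt, and cold hydrolysis should release the aldehyde faster than the vinylogous acyl bromide is attacked, the haloformylation pattern known from 4-hydroxycoumarin to 4-chloro-3-formylcoumarin.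

Step 8
Reactants: 11 2-bromo-5-oxocyclopent-1-ene-1-carbaldehyde; 7 (3E,5E,7S)-5,7-dimethylnona-3,5-dien-1-yne
Product: 13 3-[(1E,3E,5S)-3,5-dimethylhepta-1,3-dien-1-yl]cyclopenta[c]pyran-7(6H)-one, via alkynyl formyl enone 12 (not isolated)
Conditions: PdCl2(PPh3)2 (3 mol %), CuI (10 mol %), i-Pr2NEt, THF (degassed), 0 °C → rt; then 40 °C
Reagents that add atoms: none
Why: Sonogashira coupling at the doubly activated vinyl bromide gives the alkynyl formyl enone; the amine then removes the C5–H (γ to both carbonyls) and the formyl-derived enolate oxygen adds 6-endo-dig to the copper-activated alkyne, the cycloisomerisation used to close the pyran ring of azaphilones, with the dienyl group on the distal alkyne carbon expected to favour 6-endo over 5-exo closure.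

Step 9
Reactants: 13 3-[(1E,3E,5S)-3,5-dimethylhepta-1,3-dien-1-yl]cyclopenta[c]pyran-7(6H)-one
Product: 14 1-{3-[(1E,3E,5S)-3,5-dimethylhepta-1,3-dien-1-yl]-7-hydroxycyclopenta[c]pyran-6-yl}ethan-1-one (enol form of the 6-acetyl 7-ketone)
Conditions: MgBr2·OEt2, i-Pr2NEt, 1-acetylbenzotriazole, CH2Cl2, rt
Reagents that add atoms: 1-acetyl-1H-benzotriazole, CC(=O)n1nnc2ccccc12
Why: Crossed-Claisen C-acylation under soft enolisation should acylate C6, the only enolisable position, and the 1,3-diketone is held as its magnesium chelate, which should prevent a second acylation.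

Step 10
Reactants: 14 1-{3-[(1E,3E,5S)-3,5-dimethylhepta-1,3-dien-1-yl]-7-hydroxycyclopenta[c]pyran-6-yl}ethan-1-one
Product: 15 (6R)-6-acetyl-3-[(1E,3E,5S)-3,5-dimethylhepta-1,3-dien-1-yl]-6-hydroxycyclopenta[c]pyran-7(6H)-one
Conditions: KHMDS, THF, −78 °C; (+)-(camphorylsulfonyl)oxaziridine, −78 → −40 °C; aq. NH4Cl
Reagents that add atoms: (+)-(camphorylsulfonyl)oxaziridine, CC1(C)[C@@H]2CC[C@]13CS(=O)(=O)N4O[C@@]34C2
Why: Asymmetric enolate hydroxylation with the Davis oxaziridine: the potassium enolate attacks the oxaziridine oxygen through C6, the central carbon of the 1,3-dicarbonyl unit, and the camphor skeleton of the reagent differentiates the two faces of the planar enolate, which sets the C6 carbinol by reagent control (the remote side-chain centre has no influence).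

Step 11
Reactants: 15 (6R)-6-acetyl-3-[(1E,3E,5S)-3,5-dimethylhepta-1,3-dien-1-yl]-6-hydroxycyclopenta[c]pyran-7(6H)-one
Product: 16 (6R)-6-acetyl-5-chloro-3-[(1E,3E,5S)-3,5-dimethylhepta-1,3-dien-1-yl]-6-hydroxycyclopenta[c]pyran-7(6H)-one
Conditions: NCS (1.05 equiv), MeCN, 0 °C → rt
Reagents that add atoms: N-chlorosuccinimide, O=C1CCC(=O)N1Cl
Why: Electrophilic chlorination of the dienol ether O2–C3=C4–C4a=C5 at its terminus C5 (attack there gives a pyrylium ion that loses the C5 proton) is the site selectivity known for NCS chlorination of azaphilone cores; C6 is now quaternary and the side-chain diene is not activated by the ring oxygen.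

Step 12
Reactants: 16 (6R)-6-acetyl-5-chloro-3-[(1E,3E,5S)-3,5-dimethylhepta-1,3-dien-1-yl]-6-hydroxycyclopenta[c]pyran-7(6H)-one
Product: 17 (7R)-5-chloro-3-[(1E,3E,5S)-3,5-dimethylhepta-1,3-dien-1-yl]-7-hydroxy-7-methyl-6H-isochromene-6,8(7H)-dione
Conditions: Al(Ot-Bu)3 (1.5 equiv), toluene, 60 °C; aq. Rochelle salt
Reagents that add atoms: none
Why: Ligand exchange puts the tertiary C6 alkoxide on aluminium and the acetyl oxygen completes a five-membered chelate; the ring acyl carbon (C7 of 16), held perpendicular to the acetyl plane, then shifts with its bonding pair from C6 to the acetyl carbon while the old carbinol becomes a ketone, an α-ketol (acyloin) rearrangement of the type used for D-homoannulation of 17-hydroxy-20-keto steroids and, with acyl migration, seen in the humulone–isohumulone interconversion. The six-membered carbocycle is thus formed by ring expansion through a 1,2-shift (new bond C7–C8 in isochromene numbering), not by a new cyclisation. The new stereocentre C7 is set by chirality transfer: in the syn O–C–C=O chelate the migrating carbon can reach only the acetyl face on which it lies, which converts (6R)-16 into (7R)-17. The step needs the acyl carbon to migrate rather than the chlorovinyl carbon C5, and the acetyl chelate rather than the ring-ketone chelate to be productive. C5 migration would give a 1,2-dione without the C6 carbonyl conjugation, and a shift onto the ring ketone would break the vinylogous ester, so under reversible conditions 17 should be the sink. The driving force is the new O2–C3=C4–C4a=C5–C6=O conjugation, which the isolated acetyl group of 16 lacks.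

Step 13
Reactants: 17 (7R)-5-chloro-3-[(1E,3E,5S)-3,5-dimethylhepta-1,3-dien-1-yl]-7-hydroxy-7-methyl-6H-isochromene-6,8(7H)-dione
Product: 18 Sclerketide B, (7R)-5-chloro-3-[(1E,3E,5S)-3,5-dimethylhepta-1,3-dien-1-yl]-7-methyl-6,8-dioxo-7,8-dihydro-6H-isochromen-7-yl propanoate
Conditions: (EtCO)2O, DMAP (cat.), Et3N, CH2Cl2, 0 °C → rt
Reagents that add atoms: propanoic anhydride, CCC(=O)OC(=O)CC
Why: DMAP-catalysed acylation of the tertiary alcohol with the anhydride touches no stereocentre, and the ester removes the free ketol so that no reverse shift can follow.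

**Compound list**

1 | (S)-2-methylbutan-1-ol | CC[C@H](C)CO | starting material
2 | (S)-2-methylbutanal | CC[C@H](C)C=O | intermediate (not isolated)
3 | ethyl (2E,4S)-2,4-dimethylhex-2-enoate | CCOC(=O)/C(C)=C/[C@@H](C)CC | intermediate
4 | (2E,4S)-2,4-dimethylhex-2-en-1-ol | OC/C(C)=C/[C@@H](C)CC | intermediate
5 | (2E,4S)-2,4-dimethylhex-2-enal | O=C/C(C)=C/[C@@H](C)CC | intermediate
6 | trimethyl[(3E,5E,7S)-5,7-dimethylnona-3,5-dien-1-yn-1-yl]silane | C[Si](C)(C)C#C/C=C/C(C)=C/[C@@H](C)CC | intermediate
7 | (3E,5E,7S)-5,7-dimethylnona-3,5-dien-1-yne | C#C/C=C/C(C)=C/[C@@H](C)CC | intermediate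
8 | cyclopentane-1,3-dione | O=C1CCC(=O)C1 | starting material
9 | 2-[(dimethylamino)methylidene]cyclopentane-1,3-dione | CN(C)C=C1C(=O)CCC1=O | intermediate
10 | N-[(2-bromo-5-oxocyclopent-1-en-1-yl)methylidene]-N-methylmethanaminium bromide | C[N+](C)=CC1=C(Br)CCC1=O.[Br-] | intermediate (not isolated)
11 | 2-bromo-5-oxocyclopent-1-ene-1-carbaldehyde | O=CC1=C(Br)CCC1=O | intermediate
12 | 2-[(3E,5E,7S)-5,7-dimethylnona-3,5-dien-1-yn-1-yl]-5-oxocyclopent-1-ene-1-carbaldehyde | O=CC1=C(C#C/C=C/C(C)=C/[C@@H](C)CC)CCC1=O | intermediate (not isolated)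
13 | 3-[(1E,3E,5S)-3,5-dimethylhepta-1,3-dien-1-yl]cyclopenta[c]pyran-7(6H)-one | O=C1CC=C2C=C(/C=C/C(C)=C/[C@@H](C)CC)OC=C12 | intermediate
14 | 1-{3-[(1E,3E,5S)-3,5-dimethylhepta-1,3-dien-1-yl]-7-hydroxycyclopenta[c]pyran-6-yl}ethan-1-one | CC(=O)C1=C(O)C2=COC(/C=C/C(C)=C/[C@@H](C)CC)=CC2=C1 | intermediate
15 | (6R)-6-acetyl-3-[(1E,3E,5S)-3,5-dimethylhepta-1,3-dien-1-yl]-6-hydroxycyclopenta[c]pyran-7(6H)-one | CC(=O)[C@@]1(O)C(=O)C2=COC(/C=C/C(C)=C/[C@@H](C)CC)=CC2=C1 | intermediate
16 | (6R)-6-acetyl-5-chloro-3-[(1E,3E,5S)-3,5-dimethylhepta-1,3-dien-1-yl]-6-hydroxycyclopenta[c]pyran-7(6H)-one | CC(=O)[C@@]1(O)C(=O)C2=COC(/C=C/C(C)=C/[C@@H](C)CC)=CC2=C1Cl | intermediate (key-step precursor)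
17 | (7R)-5-chloro-3-[(1E,3E,5S)-3,5-dimethylhepta-1,3-dien-1-yl]-7-hydroxy-7-methyl-6H-isochromene-6,8(7H)-dione | O[C@]1(C)C(=O)C2=COC(/C=C/C(C)=C/[C@@H](C)CC)=CC2=C(Cl)C1=O | intermediate (key-step product)
18 | Sclerketide B | CCC(=O)O[C@]1(C)C(=O)C2=COC(/C=C/C(C)=C/[C@@H](C)CC)=CC2=C(Cl)C1=O | target

Total step count: 13
Longest linear sequence: 11 steps (steps 1–5, then 8–13)

**Steps most likely to fail**

1. Step 12 (key step). The chlorovinyl carbon C5 may migrate instead of the acyl carbon. Part of the material may react through a non-chelated conformer, which would erode the configuration at C7. The Lewis acid may also degrade the dienyl enol ether before the shift is complete. Fallback: the hydroxy core would be made by the oxidative dearomatisation route to azaphilones, setting out from dienyne 7 and coming back at 17. Dienyne 7 is coupled under Pd/Cu catalysis (Et3N) with 6-bromo-2,4-dihydroxy-3-methylbenzaldehyde F1 to give 6-[(3E,5E,7S)-5,7-dimethylnona-3,5-dien-1-yn-1-yl]-2,4-dihydroxy-3-methylbenzaldehyde F2. Copper(I)/chiral diamine (sparteine type)/O2 hydroxylative dearomatisation at the methyl-bearing carbon, followed by Cu(I)-mediated 6-endo cycloisomerisation, gives the des-chloro hydroxy azaphilone F3, with the enantiomer of the diamine chosen for the C7 arrangement of 17. NCS chlorination at C5 then returns to 17.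

2. Step 8. The doubly activated bromo enal may be consumed by hydrolysis or amine addition before oxidative addition, the alkyne may homocouple, the ring may close 5-exo instead of 6-endo, and the electron-rich bicyclic ketone may oligomerise. Fallback: the coupling is replaced by a carbonyl addition with transposition, setting out from enaminone 9 and dienyne 7 and coming back at 13. The lithium acetylide of 7 (n-BuLi, CeCl3, THF, −78 °C) is added to one ketone of 9 to give the tertiary propargylic carbinol 2-[(dimethylamino)methylidene]-3-[(3E,5E,7S)-5,7-dimethylnona-3,5-dien-1-yn-1-yl]-3-hydroxycyclopentan-1-one F4. Dilute aqueous acid expels water through the enamine and hydrolyses the iminium (Stork–Danheiser-type transposition) to the alkynyl formyl enone 12, which is cyclised in a separate operation with catalytic AgOTf and then Et3N to 13. This avoids bromide 11 and palladium.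

3. Step 10. Oxygen transfer to the flat enolate may show poor facial selectivity, or the sense of induction may be low for both reagent enantiomers. Fallback: induction is given up for separation, setting out from 14 and coming back at 15. Enolate 14 is oxidised with racemic 2-(phenylsulfonyl)-3-phenyloxaziridine, which gives 15 together with its C6 epimer (6S)-6-acetyl-3-[(1E,3E,5S)-3,5-dimethylhepta-1,3-dien-1-yl]-6-hydroxycyclopenta[c]pyran-7(6H)-one F5. Because the side-chain centre is fixed, the two are diastereomers and would be separated by preparative HPLC (chiral stationary phase if needed); 15 is carried on.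

Further compounds
F1 | step 12 | 6-bromo-2,4-dihydroxy-3-methylbenzaldehyde | O=Cc1c(Br)cc(O)c(C)c1O
F2 | step 12 | 6-[(3E,5E,7S)-5,7-dimethylnona-3,5-dien-1-yn-1-yl]-2,4-dihydroxy-3-methylbenzaldehyde | O=Cc1c(C#C/C=C/C(C)=C/[C@@H](C)CC)cc(O)c(C)c1O
F3 | step 12 | (7S)-3-[(1E,3E,5S)-3,5-dimethylhepta-1,3-dien-1-yl]-7-hydroxy-7-methyl-6H-isochromene-6,8(7H)-dione (same spatial arrangement at C7 as 17; the descriptor changes because Cl is absent) | O[C@]1(C)C(=O)C2=COC(/C=C/C(C)=C/[C@@H](C)CC)=CC2=CC1=O
F4 | step 8 | 2-[(dimethylamino)methylidene]-3-[(3E,5E,7S)-5,7-dimethylnona-3,5-dien-1-yn-1-yl]-3-hydroxycyclopentan-1-one (both carbinol epimers) | CN(C)C=C1C(=O)CCC1(O)C#C/C=C/C(C)=C/[C@@H](C)CC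
F5 | step 10 | (6S)-6-acetyl-3-[(1E,3E,5S)-3,5-dimethylhepta-1,3-dien-1-yl]-6-hydroxycyclopenta[c]pyran-7(6H)-one | CC(=O)[C@]1(O)C(=O)C2=COC(/C=C/C(C)=C/[C@@H](C)CC)=CC2=C1
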